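The runs are calculated for substances that don't exist.

**The decision.** As the one charging Tuesday's flask, I had to decide whether it repeated Thursday's charge for 72 min or whether the wait was pointless, since Thursday's run had nearly stopped climbing by 12 min.

| flask | Sbt | Ctl | time |
|---|---|---|---|
| Thursday's | 120 mM | 6.00 mM |  |
| Sunday's | 72.0 mM | 6.00 mM |  |
| Monday's | 120 mM | 9.00 mM |  |
| Saturday's | 360 mM | 6.00 mM |  |
| Tuesday's | 120 mM | 6.00 mM | 72 min |

| run | time / min | [Pdt] / mM |
|---|---|---|
| Thursday's run | 0.91 | 13.9 |
| Thursday's run | 2.8 | 28.2 |
| Thursday's run | 5.3 | 35.8 |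
| Thursday's run | 8.4 | 39.5 |
| Thursday's run | 12 | 41.8 |
| Sunday's run | 0.91 | 7.7 |
| Sunday's run | 2.8 | 20.7 |
| Sunday's run | 5.3 | 28.5 |
| Sunday's run | 8.4 | 31.6 |
| Sunday's run | 12 | 32.3 |
| Monday's run | 0.91 | 18.4 |
| Monday's run | 2.8 | 38.1 |
| Monday's run | 5.3 | 46.8 |
| Monday's run | 8.4 | 51.5 |
| Monday's run | 12 | 51.2 |
| Saturday's run | 0.91 | 23.0 |
| Saturday's run | 2.8 | 46.6 |
| Saturday's run | 5.3 | 55.3 |
| Saturday's run | 8.4 | 59.8 |
| Saturday's run | 12 | 62.2 |

(readings scatter by 0.6 mM)

- Overall: Sbt -> Pdt, with Ctl as catalyst.
- Constant volume, constant temperature.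
- An order is taken over about fifteen percent of the charge, up and down.

* reaction order in [Sbt] at the outset, round the charge of the Thursday's run, defined at two percent of the Sbt turned into Pdt (one fixed amount of Pdt, the same in the runs compared)
* reaction order in [Ctl] at the outset, round the charge of the Thursday's run, defined at two percent of the Sbt turned into Pdt
* Pdt in the Tuesday's run at 72 min, as a share of the Sbt charged

**Two rates.** Thursday's run made Pdt at 1.19 mM/min between its third and fourth readings, around 37.6 mM, and then at 0.639 mM/min between its fourth and fifth readings, around 40.6 mM. I divided one rate by the other, so time dropped out: if the rate falls in proportion to the Pdt still to come, the ratio of rates equals the ratio of what remains. That gave 44.1 mM as the ceiling, the plateau yield, meaning the [Pdt] at which the extended rate line reaches zero. With 0.6 mM on each reading, this was a rough reading.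

**My call.** The ceiling stood 2.31 mM above Thursday's last reading. The same line gave a fade time of 5.41 min, and the extra wait was far longer than that. So I left the charge alone, kept the full wait, and expected 36.8% on Tuesday.

**The forecast.** It gave 0.9 (0.6 to 1.2) for the order in [Sbt], 0.9 (0.6 to 1.2) for the order in [Ctl], and 38% (35.5% to 43%) for Tuesday's share, holding that “the catalyst is dying within minutes”. Its share was higher than mine.

**The result.** Tuesday's flask gave 35.9%, with orders of 0.59 in [Sbt] and 0.75 in [Ctl].

    L + Sbt → Pdt + L (45.36 /M/min)
    2 Sbt → E (4.452 /M/min)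
    Ctl → L (3.408 /min)

The step from two Sbt to E moved the readings by a root mean square of 180 in units of the scatter. My ceiling for Thursday's charge had stood 0.90 percentage points above Tuesday's share. The same division on Sunday's run gave a ceiling of 32.4 mM. With Sunday's rate of 11 mM/min, taken at two percent of Thursday's Sbt turned, the proportional fall put a quarter of Sunday's charge at 2.46 min, and Sunday's run stood there at 2.13 min.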